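The crowded C7–C1' axis is not made by biaryl coupling. It begins as an unhindered aryl–furan bond, and the substituted naphthalene ring (C1'–C2'–C3'–C4'–C4a'–C8a') is built around it. That ring carries aryl at C1', methyl at C2', hydrogen at C3' and oxygen at C4'. This is the imprint of a 2-aryl-3-methylfuran whose ring oxygen is kept as O4'. One aryne Diels–Alder reaction with 3-benzyloxybenzyne forms C1'–C8a' and C4'–C4a'. It delivers the new carbocycle with the furan oxygen as a 1,4-epoxy bridge, and O5' is already distinguished from O4'. The precursor is 8-benzyloxy-1,3-dimethyl-7-(3-methylfuran-2-yl)isoquinoline, made by Negishi coupling.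

Key step: step 9

Assumption: the SMILES carries no axial descriptor, so the drawn constitution (4'-OMe, 5'-OH, 8-OH) is made as the racemate and resolved. The ent series is taken as the M axis, to be confirmed by CD; if the assignment is the reverse, the other HPLC fraction is collected.

Step 1
Reactants: 1 1-(3-bromo-2-hydroxyphenyl)ethanone
Product: 2 1-[2-(benzyloxy)-3-bromophenyl]ethanone
Conditions: BnBr, K2CO3, DMF, 60 °C
Reagents that add atoms: benzyl bromide, BrCc1ccccc1
Why: Williamson etherification masks the future O8 with a group that tolerates organometallics, fluoride and acid and leaves by hydrogenolysis at the end.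

Step 2
Reactants: 2 1-[2-(benzyloxy)-3-bromophenyl]ethanone
Product: 4 (E)-1-[2-(benzyloxy)-3-bromophenyl]ethanone O-acetyl oxime, via oxime 3 (not isolated)
Conditions: NH2OH·HCl, NaOAc, EtOH/H2O, 80 °C; extractive work-up; Ac2O, pyridine, DMAP (cat.), CH2Cl2, rt
Reagents that add atoms: hydroxylamine hydrochloride, NO.Cl; acetic anhydride, CC(=O)OC(C)=O
Why: Oxime condensation followed by O-acetylation should give mainly the E isomer (acetoxy anti to the arene), whose nitrogen lone pair faces the free ortho C–H and whose N–O bond serves as internal oxidant in step 3.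

Step 3
Reactants: 4 (E)-O-acetyl oxime; 5 propyne
Product: 6 8-(benzyloxy)-7-bromo-1,3-dimethylisoquinoline
Conditions: [Cp*Co(CO)I2] (10 mol %), AgSbF6 (20 mol %), KOAc (20 mol %), propyne (3 equiv), ClCH2CH2Cl, 120 °C, sealed tube
Reagents that add atoms: none
Why: Oxime-directed C–H activation/alkyne annulation under trivalent-cobalt catalysis, a reaction type that accepts terminal alkynes, metalates the only free ortho C–H, inserts propyne with its CH end on the arene and closes C3–N with loss of acetate, which places methyl at C3, hydrogen at C4, bromine at C7 and benzyloxy at C8.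

Step 4
Reactants: 7 3-methylfuran
Product: 8 2-bromo-3-methylfuran
Conditions: NBS (1.0 equiv), DMF, −20 to 0 °C, dark; used promptly
Reagents that add atoms: N-bromosuccinimide, O=C1CCC(=O)N1Br
Why: Electrophilic aromatic bromination goes to the alpha carbon next to the methyl group because that methyl stabilises the sigma complex, whereas direct deprotonation of 7 would favour C5, so the metal is introduced through the bromide.

Step 5
Reactants: 8 2-bromo-3-methylfuran; 6 8-(benzyloxy)-7-bromo-1,3-dimethylisoquinoline
Product: 11 8-(benzyloxy)-1,3-dimethyl-7-(3-methylfuran-2-yl)isoquinoline, via furyllithium 9 (not isolated), via furylzinc chloride 10 (not isolated)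
Conditions: 8, n-BuLi, THF, −78 °C; ZnCl2, −78 °C to rt; 6, Pd(OAc)2 (2 mol %), SPhos (4 mol %), THF, 60 °C
Reagents that add atoms: none
Why: Bromine–lithium exchange, transmetalation and Negishi coupling form the still uncrowded C7–C2(furan) bond, and the zinc reagent is too weakly basic to touch the acidic 1-methyl group and is free of the protodemetalation that plagues 2-furylboronic acids.

Step 6
Reactants: 12 3-(benzyloxy)phenol
Product: 13 3-(benzyloxy)phenyl isopropylcarbamate
Conditions: i-PrNCO, Et3N (cat.), CH2Cl2, rt
Reagents that add atoms: isopropyl isocyanate, CC(C)N=C=O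
Why: Base-catalysed addition of the phenol to the isocyanate installs a secondary carbamate that directs metalation and can later be removed without acid.

Step 7
Reactants: 13 3-(benzyloxy)phenyl isopropylcarbamate
Product: 17 3-(benzyloxy)-2-(trimethylsilyl)phenyl isopropylcarbamate, via N-silyl carbamate 14 (not isolated), via aryllithium 15 (not isolated), via bis-silyl carbamate 16 (not isolated)
Conditions: TBSOTf, TMEDA, Et2O, 0 °C to rt; n-BuLi, TMEDA, −78 °C; TMSCl, −78 °C to rt; aq NaHSO4
Reagents that add atoms: chlorotrimethylsilane, C[Si](C)(C)Cl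
Why: Directed ortho-metalation after transient N-silylation, in which carbamate and benzyloxy group cooperate to lithiate the carbon between them at −78 °C faster than the benzylic position, is followed by a TMSCl quench and hydrolytic loss of the N-silyl group.

Step 8
Reactants: 17 3-(benzyloxy)-2-(trimethylsilyl)phenyl isopropylcarbamate
Product: 19 3-(benzyloxy)-2-(trimethylsilyl)phenyl trifluoromethanesulfonate, via silylphenol 18 (not isolated)
Conditions: DBU, Et2NH, MeCN, 40 °C; then PhNTf2, rt
Reagents that add atoms: N-phenylbis(trifluoromethanesulfonimide), O=S(=O)(N(c1ccccc1)S(=O)(=O)C(F)(F)F)C(F)(F)F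
Why: E1cB cleavage of the secondary carbamate (the isocyanate is trapped by Et2NH) and triflation of the phenoxide in the same flask avoid acid, which would protodesilylate this electron-rich arylsilane.

Step 9
Reactants: 11 8-(benzyloxy)-1,3-dimethyl-7-(3-methylfuran-2-yl)isoquinoline; 19 3-(benzyloxy)-2-(trimethylsilyl)phenyl trifluoromethanesulfonate
Product: 21 rac-(1R,4S)-5-(benzyloxy)-1-[8-(benzyloxy)-1,3-dimethylisoquinolin-7-yl]-2-methyl-1,4-dihydro-1,4-epoxynaphthalene, via 3-benzyloxybenzyne 20 (not isolated)
Conditions: CsF (4 equiv), MeCN/toluene 1:1, rt, 19 (1.6 equiv) added by syringe pump over 4 h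
Reagents that add atoms: none
Why: Fluoride attacks the silicon of 19 and triflate leaves, releasing aryne 20, whose strained in-plane pi bond adds suprafacially across C2 and C5 of the furan in a concerted, asynchronous [4+2] cycloaddition, the well-established aryne–furan Diels–Alder reaction of o-silylaryl triflates. The six-membered carbocycle C1'–C2'–C3'–C4'–C4a'–C8a' closes by intermolecular [4+2] annulation (new bonds C1'–C8a' and C4'–C4a') while the furan oxygen becomes the 1,4-epoxy bridge. C1' and C4' are fixed relative to each other by the bridge, because both bonds must form on one face of the furan; nothing controls the absolute sense, so 21 is racemic, and both centres are erased in step 10. The step needs orientation, with furan C2 joining the aryne carbon meta to the benzyloxy group (the electrophilic end of this polarised aryne): the 3-methyl group raises the HOMO coefficient at C2 as in isoprene, the isoquinolinyl ring, twisted by 3-Me and O8-benzyl and electron-poor, feeds little density to C5, and the OCH2Ph arm, which can lie in the ring plane beside the hydrogen-free aryne carbon, repels the aryl group in the opposite orientation. It also needs chemoselectivity for the furan over N2, which the 1- and 3-methyl groups (the former buttressed by O8-benzyl) and the slow release of the aryne into an excess of furan should provide. Steric crowding at the future axis builds up only during this ring growth, so no congested biaryl coupling is needed.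

Step 10
Reactants: 21 oxa-bridged adduct
Product: 22 rac-8-(benzyloxy)-4-[8-(benzyloxy)-1,3-dimethylisoquinolin-7-yl]-3-methylnaphthalen-1-ol
Conditions: TFA (10 equiv), CH2Cl2, 0 °C to rt; then aq NaHCO3/MeOH
Reagents that add atoms: none
Why: In this acid-catalysed isomerisation of a 1,4-epoxy-1,4-dihydronaphthalene to a 1-naphthol, heterolysis of C1'–O and loss of H4' aromatise the ring with oxygen on C4' and turn the two centres into the racemic C7–C1' axis, while ionisation at C4' is no exit because C1' bears no hydrogen, so it either reverts or, after trifluoroacetate capture at C4' and loss of water from C1', gives the naphthyl trifluoroacetate that the basic work-up cleaves to the same naphthol.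

Step 11
Reactants: 22 4'-naphthol
Product: 23 rac-8-(benzyloxy)-7-[5-(benzyloxy)-4-methoxy-2-methylnaphthalen-1-yl]-1,3-dimethylisoquinoline
Conditions: MeI (1.1 equiv), K2CO3, DMF, rt
Reagents that add atoms: iodomethane, CI
Why: Williamson O-methylation meets only one free hydroxy group, and the naphtholate should outrun the nitrogen flanked by two methyl groups when MeI is kept near one equivalent.

Step 12
Reactants: 23 bis(benzyl) ether
Product: 24 rac-7-(5-hydroxy-4-methoxy-2-methylnaphthalen-1-yl)-1,3-dimethylisoquinolin-8-ol
Conditions: H2 (1 atm), 10 % Pd/C, MeOH/EtOAc, rt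
Reagents that add atoms: none
Why: Hydrogenolysis of both benzyl aryl ethers under neutral conditions at atmospheric pressure should leave the methyl ether and both aromatic ring systems untouched.

Step 13
Reactants: 24 racemic biaryl
Product: 25 ent-dioncophylleine A (single atropo-enantiomer, axis taken as M)
Conditions: preparative HPLC, cellulose tris(3,5-dimethylphenylcarbamate) phase, n-hexane/i-PrOH/Et2NH, rt
Reagents that add atoms: none
Why: In this resolution on a chiral phase the axis, flanked by O8, the 2'-methyl group and the peri C8'–H, should be configurationally stable at rt, so the enantiomers can be separated and assigned by CD.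

Compound list
1 | 1-(3-bromo-2-hydroxyphenyl)ethanone | CC(=O)c1cccc(Br)c1O | starting material
2 | 1-[2-(benzyloxy)-3-bromophenyl]ethanone | CC(=O)c1cccc(Br)c1OCc1ccccc1 | intermediate
3 | (E)-1-[2-(benzyloxy)-3-bromophenyl]ethanone oxime | C/C(=N\O)c1cccc(Br)c1OCc1ccccc1 | intermediate
4 | (E)-1-[2-(benzyloxy)-3-bromophenyl]ethanone O-acetyl oxime | C/C(=N\OC(C)=O)c1cccc(Br)c1OCc1ccccc1 | intermediate
5 | propyne | CC#C | starting material
6 | 8-(benzyloxy)-7-bromo-1,3-dimethylisoquinoline | Cc1cc2ccc(Br)c(OCc3ccccc3)c2c(C)n1 | intermediate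
7 | 3-methylfuran | Cc1ccoc1 | starting material
8 | 2-bromo-3-methylfuran | Cc1ccoc1Br | intermediate
9 | (3-methylfuran-2-yl)lithium | [Li]c1occc1C | intermediate
10 | (3-methylfuran-2-yl)zinc chloride | Cl[Zn]c1occc1C | intermediate
11 | 8-(benzyloxy)-1,3-dimethyl-7-(3-methylfuran-2-yl)isoquinoline | Cc1ccoc1-c1ccc2cc(C)nc(C)c2c1OCc1ccccc1 | intermediate
12 | 3-(benzyloxy)phenol | Oc1cccc(OCc2ccccc2)c1 | starting material
13 | 3-(benzyloxy)phenyl isopropylcarbamate | CC(C)NC(=O)Oc1cccc(OCc2ccccc2)c1 | intermediate
14 | 3-(benzyloxy)phenyl N-(tert-butyldimethylsilyl)-N-isopropylcarbamate | CC(C)N(C(=O)Oc1cccc(OCc2ccccc2)c1)[Si](C)(C)C(C)(C)C | intermediate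
15 | 2-lithio derivative of 14 | CC(C)N(C(=O)Oc1cccc(OCc2ccccc2)c1[Li])[Si](C)(C)C(C)(C)C | intermediate
16 | 3-(benzyloxy)-2-(trimethylsilyl)phenyl N-(tert-butyldimethylsilyl)-N-isopropylcarbamate | CC(C)N(C(=O)Oc1cccc(OCc2ccccc2)c1[Si](C)(C)C)[Si](C)(C)C(C)(C)C | intermediate
17 | 3-(benzyloxy)-2-(trimethylsilyl)phenyl isopropylcarbamate | CC(C)NC(=O)Oc1cccc(OCc2ccccc2)c1[Si](C)(C)C | intermediate
18 | 3-(benzyloxy)-2-(trimethylsilyl)phenol (present as its DBU salt) | Oc1cccc(OCc2ccccc2)c1[Si](C)(C)C | intermediate
19 | 3-(benzyloxy)-2-(trimethylsilyl)phenyl trifluoromethanesulfonate | C[Si](C)(C)c1c(OCc2ccccc2)cccc1OS(=O)(=O)C(F)(F)F | intermediate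
20 | 3-benzyloxybenzyne | C1#CC(OCc2ccccc2)=CC=C1 | intermediate
21 | rac-(1R,4S)-5-(benzyloxy)-1-[8-(benzyloxy)-1,3-dimethylisoquinolin-7-yl]-2-methyl-1,4-dihydro-1,4-epoxynaphthalene (one enantiomer drawn) | CC1=C[C@@H]2O[C@@]1(c1ccc3cc(C)nc(C)c3c1OCc1ccccc1)c1cccc(OCc3ccccc3)c12 | intermediate
22 | rac-8-(benzyloxy)-4-[8-(benzyloxy)-1,3-dimethylisoquinolin-7-yl]-3-methylnaphthalen-1-ol | Cc1cc(O)c2c(OCc3ccccc3)cccc2c1-c1ccc2cc(C)nc(C)c2c1OCc1ccccc1 | intermediate
23 | rac-8-(benzyloxy)-7-[5-(benzyloxy)-4-methoxy-2-methylnaphthalen-1-yl]-1,3-dimethylisoquinoline | Cc1cc(OC)c2c(OCc3ccccc3)cccc2c1-c1ccc2cc(C)nc(C)c2c1OCc1ccccc1 | intermediate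
24 | rac-7-(5-hydroxy-4-methoxy-2-methylnaphthalen-1-yl)-1,3-dimethylisoquinolin-8-ol | COc1cc(C)c(-c2ccc3cc(C)nc(C)c3c2O)c2cccc(O)c12 | intermediate
25 | ent-dioncophylleine A, single atropo-enantiomer (axis taken as M; not expressible in SMILES) | COc1cc(C)c(-c2ccc3cc(C)nc(C)c3c2O)c2cccc(O)c12 | target

Total step count: 13. Longest linear sequence: 9 (steps 1, 2, 3, 5, 9, 10, 11, 12, 13).

Steps most likely to fail

**Step 9.**
- **Risk:** the orientation may erode or invert. The unsubstituted C5 is usually the more nucleophilic terminus of a 2-substituted furan and may lead the bonding to the electrophilic aryne carbon. N-arylation of the isoquinoline may also consume aryne.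
- **Fallback (from 11, back at 21):** the polarity of the aryne is reversed. A boryl group is a sigma donor that makes the neighbouring aryne carbon the electrophilic one. 3-Borylarynes are known to give the distal adducts with 2-substituted furans, so boron serves as a masked O5'.
- **Sequence:** commercial 2,6-diiodophenol is magnesiated once (MeMgCl/LiCl, then i-PrMgCl, THF) and quenched with i-PrOBpin to give 2-iodo-6-(pinacolboryl)phenol F1. Tf2O/pyridine converts it to 2-iodo-6-(pinacolboryl)phenyl triflate F2. i-PrMgCl·LiCl at −78 °C in the presence of 11 releases 3-(pinacolboryl)benzyne F3, which should add to give the 5-boryl oxa-bridged adduct F4. NaBO3·4H2O in THF/H2O oxidises it to the 5-hydroxy oxa-bridged adduct F5. BnBr/K2CO3 in DMF then returns to 21.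

**Step 10.**
- **Risk:** the wrong bridge bond may ionise. Cleavage of C4'–O gives a cation supported by the ortho O5' donor and by the 2'-methyl group at its allyl terminus, whereas the C1' cation carries a protonated isoquinolinyl group. Material may then drain away by 1,2-shift of the aryl group to C2'. It may also be lost by deprotonation of the 2'-methyl group followed by departure of the C1' hydroxy group.
- **Fallback (from 21, back at 23, skipping step 11):** the favoured ionisation is put to use.
- **Sequence:** camphorsulfonic acid (1.2 equiv) in MeOH at 0 °C opens the bridge at C4' and methanol is captured there. This gives 5-(benzyloxy)-1-[8-(benzyloxy)-1,3-dimethylisoquinolin-7-yl]-4-methoxy-2-methyl-1,4-dihydronaphthalen-1-ol F6. MsCl/Et3N in CH2Cl2 then activates only the tertiary C1' hydroxy group under non-acidic conditions, and 1,4-elimination with loss of H4' aromatises directly to 23.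

**Step 3.**
- **Risk:** C–H metalation may be slow, because the ortho-benzyloxy group twists the oxime out of the arene plane and raises the share of the unreactive Z isomer. The volatile terminal alkyne may also be lost or oligomerise.
- **Fallback (from 3, here isolated, back at 6):** alkyne insertion is replaced by C–H alkylation with an oxidised alkyne equivalent.
- **Sequence:** [Cp*RhCl2]2/CsOAc in MeOH at 60 °C with 2-oxopropyl methanesulfonate acetonylates the ortho position. The oxime nitrogen then condenses onto the ketone to give 8-(benzyloxy)-7-bromo-1,3-dimethylisoquinoline 2-oxide F7. B2pin2 in MeCN at 70 °C deoxygenates it to 6.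

Further compounds
F1 | step 9 | 2-iodo-6-(4,4,5,5-tetramethyl-1,3,2-dioxaborolan-2-yl)phenol | CC1(C)OB(OC1(C)C)c1cccc(I)c1O
F2 | step 9 | 2-iodo-6-(4,4,5,5-tetramethyl-1,3,2-dioxaborolan-2-yl)phenyl trifluoromethanesulfonate | CC1(C)OB(OC1(C)C)c1cccc(I)c1OS(=O)(=O)C(F)(F)F
F3 | step 9 | 3-(4,4,5,5-tetramethyl-1,3,2-dioxaborolan-2-yl)benzyne | CC1(C)OB(OC1(C)C)C1=CC=CC#C1
F4 | step 9 | racemic 1-[8-(benzyloxy)-1,3-dimethylisoquinolin-7-yl]-2-methyl-5-(pinacolboryl)-1,4-dihydro-1,4-epoxynaphthalene (one enantiomer drawn) | CC1=C[C@@H]2O[C@@]1(c1ccc3cc(C)nc(C)c3c1OCc1ccccc1)c1cccc(B3OC(C)(C)C(C)(C)O3)c12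
F5 | step 9 | racemic 1-[8-(benzyloxy)-1,3-dimethylisoquinolin-7-yl]-2-methyl-1,4-dihydro-1,4-epoxynaphthalen-5-ol (one enantiomer drawn) | CC1=C[C@@H]2O[C@@]1(c1ccc3cc(C)nc(C)c3c1OCc1ccccc1)c1cccc(O)c12
F6 | step 10 | 5-(benzyloxy)-1-[8-(benzyloxy)-1,3-dimethylisoquinolin-7-yl]-4-methoxy-2-methyl-1,4-dihydronaphthalen-1-ol (racemic cis/trans mixture) | COC1C=C(C)C(O)(c2ccc3cc(C)nc(C)c3c2OCc2ccccc2)c2cccc(OCc3ccccc3)c12
F7 | step 3 | 8-(benzyloxy)-7-bromo-1,3-dimethylisoquinoline 2-oxide | Cc1cc2ccc(Br)c(OCc3ccccc3)c2c(C)[n+]1[O-]
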